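## Retrosynthetic overview

1. Target ⇐ spiro ketone carrying the exocyclic methylene: the hindered ketone becomes the vinyl bromide and the doubly allylic CH2 becomes the enone carbonyl.
2. Ring A and the spiro centre ⇐ Fe–H-initiated radical 6-exo-dig closure of a ring-B tertiary radical onto a tethered terminal alkyne; ring A is formed last and the ring-B halogens steer the spiro configuration.
3. trans-Bromochloride of ring B ⇐ Shi epoxide of a cyclohexa-1,4-diene (bromide opening, then chloride with retention).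
4. Ring B (formed first) ⇐ cobalt-catalysed [4+2] of isoprene with an α,α-dimethyl alkynyl ketone; the alkyne tether comes from enolate propargylation.

Assumption: 1, 3 and 5 are purchased, and the D-fructose-derived Shi ketone attacks the methyl-bearing ring olefin of 6 from the same face as it does 1-phenylcyclohexene.

## Route

Step 1
Reactants: 1 2,2-dimethylbut-3-ynoic acid
Product: 2 3,3-dimethylpent-4-yn-2-one
Conditions: MeLi (3.2 equiv), Et2O, 0 °C → rt; then ice-water
Reagents that add atoms: methyllithium, [Li]C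
Why: Organolithium addition to the lithium carboxylate gives a stable gem-dialkoxide that collapses to the methyl ketone only on hydrolysis (acid-to-ketone synthesis); no stereocentre.

Step 2
Reactants: 2 3,3-dimethylpent-4-yn-2-one; 3 isoprene (2-methylbuta-1,3-diene)
Product: 4 3-methyl-3-(4-methylcyclohexa-1,4-dien-1-yl)butan-2-one
Conditions: CoBr2(dppe) (5 mol%), Zn (10 mol%), ZnI2 (10 mol%), CH2Cl2, rt
Reagents that add atoms: none
Why: Cobalt-catalysed neutral Diels–Alder of a 2-substituted diene with an unactivated terminal alkyne gives the 1,4-disubstituted ("para") cyclohexa-1,4-diene; no stereocentre.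

Step 3
Reactants: 4 3-methyl-3-(4-methylcyclohexa-1,4-dien-1-yl)butan-2-one; 5 propargyl bromide (3-bromoprop-1-yne)
Product: 6 2-methyl-2-(4-methylcyclohexa-1,4-dien-1-yl)hept-6-yn-3-one
Conditions: LiN(iPr)2, THF, −78 °C; then 5, DMPU, −78 → 0 °C
Reagents that add atoms: none
Why: Kinetic enolate alkylation; the methyl group is the only enolisable position, so C-propargylation is regiospecific.

Step 4
Reactants: 6 2-methyl-2-(4-methylcyclohexa-1,4-dien-1-yl)hept-6-yn-3-one
Product: 7 2-methyl-2-[(1R,6S)-6-methyl-7-oxabicyclo[4.1.0]hept-3-en-3-yl]hept-6-yn-3-one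
Conditions: D-fructose-derived Shi ketone (30 mol%), KHSO5, K2CO3, Bu4NHSO4 (cat.), MeCN/CH2(OMe)2/aq. Na2B4O7 buffer, 0 °C
Reagents that add atoms: potassium peroxymonosulfate KHSO5, [K+].[O-]S(=O)(=O)OO
Why: Shi asymmetric epoxidation; the chiral dioxirane attacks the methyl-bearing olefin (the other is shielded by the quaternary acyl-bearing carbon, the alkyne is inert), and the spiro transition state sets both epoxide carbons (1R,6S).

Step 5
Reactants: 7 2-methyl-2-[(1R,6S)-6-methyl-7-oxabicyclo[4.1.0]hept-3-en-3-yl]hept-6-yn-3-one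
Product: 8 2-[(4S,5S)-5-bromo-4-hydroxy-4-methylcyclohex-1-en-1-yl]-2-methylhept-6-yn-3-one
Conditions: Li2NiBr4, THF, 0 °C → rt; aqueous work-up
Reagents that add atoms: Li2NiBr4, [Li+].[Li+].[Ni+2].[Br-].[Br-].[Br-].[Br-]
Why: SN2 epoxide opening by soft bromide at the less hindered secondary carbon; inversion there sets the C–Br centre (5S) trans to the untouched tertiary C–O (4S).

Step 6
Reactants: 8 2-[(4S,5S)-5-bromo-4-hydroxy-4-methylcyclohex-1-en-1-yl]-2-methylhept-6-yn-3-one
Product: 9 2-[(4S,5S)-5-bromo-4-chloro-4-methylcyclohex-1-en-1-yl]-2-methylhept-6-yn-3-one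
Conditions: SOCl2, Et2O, −20 → 0 °C
Reagents that add atoms: thionyl chloride, O=S(Cl)Cl
Why: The tertiary chlorosulfite ionises with neighbouring-group participation of the anti bromine; chloride opens the bromonium ion at the tertiary carbon on the face the oxygen left, so the C–Cl centre forms with retention (4S) and the bromochloride is trans.

Step 7
Reactants: 9 2-[(4S,5S)-5-bromo-4-chloro-4-methylcyclohex-1-en-1-yl]-2-methylhept-6-yn-3-one
Product: 10 (6S,8S,9S)-8-bromo-9-chloro-1,1,9-trimethyl-5-methylidenespiro[5.5]undecan-2-one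
Conditions: Fe(acac)3 (2 equiv), PhSiH3 (3 equiv), EtOH/HOCH2CH2OH, 60 °C, 0.01 M
Reagents that add atoms: none
Why: Proposed new method: Fe–H hydrogen-atom transfer to the ring olefin gives the tertiary ring-B radical, which closes 6-exo-dig onto the terminal alkyne (helped by the CMe2–C(=O) tether), and the vinyl radical is quenched by PhSiH3/EtOH, so one step makes the spiro quaternary centre next to CMe2 and the exocyclic methylene; the new bond should form axially on the chair that keeps Br, Cl and the CMe2 arm equatorial (trans to Br, cis to Cl, 6S), because axial attack on the flipped chair meets the syn-axial Br; closest known reaction type: Fe(acac)3/PhSiH3 reductive radical cyclisation of 1,6-enynes (5-exo-dig) and MHAT Giese cyclisations that build quaternary centres.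

Step 8
Reactants: 10 (6S,8S,9S)-8-bromo-9-chloro-1,1,9-trimethyl-5-methylidenespiro[5.5]undecan-2-one
Product: 11 (6S,8S,9S)-2,8-dibromo-9-chloro-1,1,9-trimethyl-5-methylidenespiro[5.5]undec-2-ene
Conditions: (PhO)3P, Br2, CH2Cl2, −60 °C; then 10, Et3N, −60 °C → reflux
Reagents that add atoms: bromine, BrBr (delivered as (PhO)3PBr2)
Why: Halophosphonium-mediated conversion of an enolisable ketone into its vinyl bromide; the ketone can enolise only toward the CH2, so the bromide lands next to CMe2.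

Step 9
Reactants: 11 (6S,8S,9S)-2,8-dibromo-9-chloro-1,1,9-trimethyl-5-methylidenespiro[5.5]undec-2-ene
Product: 13 (6S,8S,9S)-4,8-dibromo-9-chloro-5,5,9-trimethyl-1-methylidenespiro[5.5]undec-3-en-2-one, via allylic alcohol 12 (not isolated)
Conditions: SeO2 (30 mol%), t-BuOOH, CH2Cl2, 0 °C → rt; then MnO2, rt, same flask
Reagents that add atoms: SeO2, O=[Se]=O (catalytic oxygen carrier); tert-butyl hydroperoxide, CC(C)(C)OO (terminal oxygen source)
Why: SeO2 allylic hydroxylation (ene reaction, then [2,3]-sigmatropic shift) of the exocyclic olefin puts OH on the only allylic CH2 and returns the methylene; MnO2 then oxidises the doubly allylic alcohol to the cross-conjugated dienone, so the carbinol centre is not retained.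

## Compound list

1 | 2,2-dimethylbut-3-ynoic acid | C#CC(C)(C)C(=O)O | starting material
2 | 3,3-dimethylpent-4-yn-2-one | CC(=O)C(C)(C)C#C | intermediate
3 | isoprene (2-methylbuta-1,3-diene) | C=CC(C)=C | starting material
4 | 3-methyl-3-(4-methylcyclohexa-1,4-dien-1-yl)butan-2-one | CC(=O)C(C)(C)C1=CCC(C)=CC1 | intermediate
5 | propargyl bromide (3-bromoprop-1-yne) | BrCC#C | starting material
6 | 2-methyl-2-(4-methylcyclohexa-1,4-dien-1-yl)hept-6-yn-3-one | C#CCCC(=O)C(C)(C)C1=CCC(C)=CC1 | intermediate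
7 | 2-methyl-2-[(1R,6S)-6-methyl-7-oxabicyclo[4.1.0]hept-3-en-3-yl]hept-6-yn-3-one | C#CCCC(=O)C(C)(C)C1=CC[C@]2(C)O[C@@H]2C1 | intermediate
8 | 2-[(4S,5S)-5-bromo-4-hydroxy-4-methylcyclohex-1-en-1-yl]-2-methylhept-6-yn-3-one | C#CCCC(=O)C(C)(C)C1=CC[C@](C)(O)[C@@H](Br)C1 | intermediate
9 | 2-[(4S,5S)-5-bromo-4-chloro-4-methylcyclohex-1-en-1-yl]-2-methylhept-6-yn-3-one | C#CCCC(=O)C(C)(C)C1=CC[C@](C)(Cl)[C@@H](Br)C1 | intermediate
10 | (6S,8S,9S)-8-bromo-9-chloro-1,1,9-trimethyl-5-methylidenespiro[5.5]undecan-2-one | C=C1CCC(=O)C(C)(C)[C@]12CC[C@](C)(Cl)[C@@H](Br)C2 | intermediate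
11 | (6S,8S,9S)-2,8-dibromo-9-chloro-1,1,9-trimethyl-5-methylidenespiro[5.5]undec-2-ene | C=C1CC=C(Br)C(C)(C)[C@]12CC[C@](C)(Cl)[C@@H](Br)C2 | intermediate
12 | (6S,8S,9S)-4,8-dibromo-9-chloro-5,5,9-trimethyl-1-methylidenespiro[5.5]undec-3-en-2-ol (both C2 epimers) | C=C1C(O)C=C(Br)C(C)(C)[C@]12CC[C@](C)(Cl)[C@@H](Br)C2 | intermediate
13 | (6S,8S,9S)-4,8-dibromo-9-chloro-5,5,9-trimethyl-1-methylidenespiro[5.5]undec-3-en-2-one | C=C1C(=O)C=C(Br)C(C)(C)[C@]12CC[C@](C)(Cl)[C@@H](Br)C2 | target

## Count and risks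

Total steps: 9. Longest linear sequence: 9 (1 → 13).

**Step 7 (radical spirocyclisation).** The tertiary radical may be reduced, or may take the propargylic hydrogen by a 1,5-shift, before it closes on the unactivated alkyne, and the facial ratio at the spiro centre is untested. Fallback: set out from 9 and C-silylate the terminal alkyne (N,O-bis(trimethylsilyl)acetamide, cat. Me4N pivalate, MeCN, rt) to give 2-[(4S,5S)-5-bromo-4-chloro-4-methylcyclohex-1-en-1-yl]-2-methyl-7-(trimethylsilyl)hept-6-yn-3-one F4. The same Fe(acac)3/PhSiH3 treatment now closes onto a silyl alkyne, which gives an α-silyl vinyl radical and is not itself attacked by Fe–H, and delivers (6R,8S,9S)-8-bromo-9-chloro-1,1,9-trimethyl-5-[(trimethylsilyl)methylidene]spiro[5.5]undecan-2-one F5 as an olefin-isomer mixture. Protodesilylation (CF3CO2H, CH2Cl2, 0 °C) comes back to the route at 10.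

**Step 8 (vinyl bromide from a ketone flanked by a quaternary carbon).** The halophosphonium reagent may fail on so hindered a carbonyl. Fallback: set out from 10 and trap the enolate (KN(SiMe3)2, PhNTf2, THF, −78 °C) as (6S,8S,9S)-8-bromo-9-chloro-1,1,9-trimethyl-5-methylidenespiro[5.5]undec-2-en-2-yl trifluoromethanesulfonate F6. The SeO2/t-BuOOH then MnO2 sequence of step 9 gives, through (6S,8S,9S)-8-bromo-9-chloro-4-hydroxy-1,1,9-trimethyl-5-methylidenespiro[5.5]undec-2-en-2-yl trifluoromethanesulfonate F7, the vinylogous acyl triflate (6R,8S,9S)-8-bromo-9-chloro-1,1,9-trimethyl-5-methylidene-4-oxospiro[5.5]undec-2-en-2-yl trifluoromethanesulfonate F8. LiBr in acetone replaces the triflate by addition–elimination and comes back to the route at 13.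

**Step 4 (enantioselective epoxidation of a non-conjugated cyclic trisubstituted olefin).** The enantiomeric excess may be insufficient. Fallback: set out from 6, epoxidise with m-chloroperbenzoic acid (NaHCO3, CH2Cl2, 0 °C) and run steps 5 and 6 on the racemate. This carries along 2-methyl-2-[(1S,6R)-6-methyl-7-oxabicyclo[4.1.0]hept-3-en-3-yl]hept-6-yn-3-one F1, 2-[(4R,5R)-5-bromo-4-hydroxy-4-methylcyclohex-1-en-1-yl]-2-methylhept-6-yn-3-one F2 and 2-[(4R,5R)-5-bromo-4-chloro-4-methylcyclohex-1-en-1-yl]-2-methylhept-6-yn-3-one F3. Preparative chromatography on a chiral stationary phase removes F3 and comes back to the route at 9.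

## Further compounds

F1 | step 4 | 2-methyl-2-[(1S,6R)-6-methyl-7-oxabicyclo[4.1.0]hept-3-en-3-yl]hept-6-yn-3-one | C#CCCC(=O)C(C)(C)C1=CC[C@@]2(C)O[C@H]2C1
F2 | step 4 | 2-[(4R,5R)-5-bromo-4-hydroxy-4-methylcyclohex-1-en-1-yl]-2-methylhept-6-yn-3-one | C#CCCC(=O)C(C)(C)C1=CC[C@@](C)(O)[C@H](Br)C1
F3 | step 4 | 2-[(4R,5R)-5-bromo-4-chloro-4-methylcyclohex-1-en-1-yl]-2-methylhept-6-yn-3-one | C#CCCC(=O)C(C)(C)C1=CC[C@@](C)(Cl)[C@H](Br)C1
F4 | step 7 | 2-[(4S,5S)-5-bromo-4-chloro-4-methylcyclohex-1-en-1-yl]-2-methyl-7-(trimethylsilyl)hept-6-yn-3-one | C[Si](C)(C)C#CCCC(=O)C(C)(C)C1=CC[C@](C)(Cl)[C@@H](Br)C1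
F5 | step 7 | (6R,8S,9S)-8-bromo-9-chloro-1,1,9-trimethyl-5-[(trimethylsilyl)methylidene]spiro[5.5]undecan-2-one | C[Si](C)(C)C=C1CCC(=O)C(C)(C)[C@]12CC[C@](C)(Cl)[C@@H](Br)C2
F6 | step 8 | (6S,8S,9S)-8-bromo-9-chloro-1,1,9-trimethyl-5-methylidenespiro[5.5]undec-2-en-2-yl trifluoromethanesulfonate | C=C1CC=C(OS(=O)(=O)C(F)(F)F)C(C)(C)[C@]12CC[C@](C)(Cl)[C@@H](Br)C2
F7 | step 8 | (6S,8S,9S)-8-bromo-9-chloro-4-hydroxy-1,1,9-trimethyl-5-methylidenespiro[5.5]undec-2-en-2-yl trifluoromethanesulfonate | C=C1C(O)C=C(OS(=O)(=O)C(F)(F)F)C(C)(C)[C@]12CC[C@](C)(Cl)[C@@H](Br)C2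
F8 | step 8 | (6R,8S,9S)-8-bromo-9-chloro-1,1,9-trimethyl-5-methylidene-4-oxospiro[5.5]undec-2-en-2-yl trifluoromethanesulfonate | C=C1C(=O)C=C(OS(=O)(=O)C(F)(F)F)C(C)(C)[C@]12CC[C@](C)(Cl)[C@@H](Br)C2
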